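**Strategy.** The biaryl bond C2–C2' is traced back to a C3–C2' bond. In phenol ring A (C1 CH2, C2 biaryl, C3 OH, C4 OMe) the pair C3–OH/C4–OMe is the retron of an o-quinone monoketal whose carbonyl C3 has taken up ring B. In the key step acid ionizes the C4 ketal, ring B shifts from C3 to C2 and ring A aromatizes. The nine-membered carbocycle (the eight ring atoms plus C3) contracts to the eight-membered ring, the biaryl bond forms and the free phenol appears. The same acid closes the tetrahydrofuran at C7. The precursor is a bridged nine-membered triol carrying a dienol ketal.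

Key step: step 12

Atom names used below: ring A (phenol ring) has C1 (bears C7'H2), C2 (biaryl), C3 (OH), C4 and C5 (OMe), C6 (H). Ring B has C1' (bears C7), C2' (biaryl), C3'–C5' (OMe), C6' (H). C7 is the O–CH–aryl carbon, C8 the CH–CH3 carbon, C8' the CH that bears C7'H2 and C9'H2–O.

Assumption: the SMILES fixes C7, C8 and C8' (all R) and leaves the biaryl axis open; the axis is taken to settle in the one configuration that the oxygen-bridged eight-membered ring allows.

Remark: the carbinol carbon C3 of ring A in compounds 14–17 and C7 in 17 are formed as epimer mixtures; both centres are erased or reset in step 12. Compounds 1, 3 and 11 are commercial.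

Step 1
Reactants: 1 3-hydroxy-4,5-dimethoxybenzaldehyde
Product: 2 3-(benzyloxy)-4,5-dimethoxybenzaldehyde
Conditions: BnBr, K2CO3, DMF, rt
Reagents that add atoms: benzyl bromide BrCc1ccccc1
Why: Williamson etherification; the benzyl ether shields the phenol from the Stobbe base and from O-methylation in step 5.

Step 2
Reactants: 2 3-(benzyloxy)-4,5-dimethoxybenzaldehyde; 3 dimethyl succinate
Product: 4 (E)-4-[3-(benzyloxy)-4,5-dimethoxyphenyl]-3-(methoxycarbonyl)but-3-enoic acid
Conditions: KOtBu, tBuOH, reflux; then aq. HCl
Reagents that add atoms: none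
Why: Stobbe condensation; opening of the paraconic ester intermediate should give the (E)-half-ester with the free acid on the saturated arm.

Step 3
Reactants: 4 (E)-half-ester
Product: 5 (3R)-4-[3-(benzyloxy)-4,5-dimethoxyphenyl]-3-(methoxycarbonyl)butanoic acid
Conditions: [Rh(cod)((S,S)-Et-DuPhos)]BF4 (1 mol %), H2 (5 bar), NEt3 (1 equiv), MeOH, rt
Reagents that add atoms: none
Why: Rhodium-catalysed asymmetric hydrogenation of an itaconate-type half-ester with carboxylate binding; the ligand enantiomer is the one that sets C8' as R (to be confirmed on the first batch, the antipodal ligand being the remedy).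

Step 4
Reactants: 5 (3R)-acid ester
Product: 7 (4R)-4-[3-(benzyloxy)-4,5-dimethoxybenzyl]dihydrofuran-2(3H)-one, via hydroxy acid 6 (not isolated)
Conditions: LiBH4, THF, 0 °C to rt; then 2 M HCl, rt
Reagents that add atoms: none
Why: Chemoselective ester reduction (the lithium carboxylate is inert to LiBH4) followed by acid lactonisation; C8' is not touched.

Step 5
Reactants: 7 (4R)-lactone
Product: 8 (3R,4R)-4-[3-(benzyloxy)-4,5-dimethoxybenzyl]-3-methyldihydrofuran-2(3H)-one
Conditions: LiN(iPr)2 (1.1 equiv), THF, −78 °C; MeI, −78 to −40 °C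
Reagents that add atoms: methyl iodide CI
Why: Lactone enolate alkylation; methyl iodide should approach anti to the C8' benzyl group and so set C8 trans (3R,4R).

Step 6
Reactants: 8 (3R,4R)-benzyl ether lactone
Product: 9 (3R,4R)-4-(3-hydroxy-4,5-dimethoxybenzyl)-3-methyldihydrofuran-2(3H)-one
Conditions: H2 (1 atm), Pd/C (10 %), EtOAc, rt
Reagents that add atoms: none
Why: Hydrogenolysis of the benzyl ether; the lactone and both stereocentres are inert.

Step 7
Reactants: 9 phenol lactone
Product: 10 (3R,4R)-3-methyl-4-[(4,4,5-trimethoxy-3-oxocyclohexa-1,5-dien-1-yl)methyl]dihydrofuran-2(3H)-one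
Conditions: PhI(OAc)2 (1.05 equiv), MeOH, 0 °C, 15 min; used at once
Reagents that add atoms: methanol CO
Why: Oxidative dearomatisation of a 2-methoxyphenol with PhI(OAc)2; methanol should add to the methoxy-bearing ortho carbon C4 and give the o-quinone monoketal with C3 as the carbonyl.

Step 8
Reactants: 11 5-bromo-1,2,3-trimethoxybenzene
Product: 12 5-bromo-4-iodo-1,2,3-trimethoxybenzene
Conditions: N-iodosuccinimide, CF3CO2H (cat.), MeCN, rt
Reagents that add atoms: N-iodosuccinimide O=C1CCC(=O)N1I
Why: Electrophilic aromatic iodination at the only kind of free position, which is ortho and para to methoxy groups.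

Step 9
Reactants: 10 dienone ketal lactone; 12 5-bromo-4-iodo-1,2,3-trimethoxybenzene
Product: 14 (3R,4R)-4-{[3-(6-bromo-2,3,4-trimethoxyphenyl)-3-hydroxy-4,4,5-trimethoxycyclohexa-1,5-dien-1-yl]methyl}-3-methyldihydrofuran-2(3H)-one (both C3 epimers), via aryl Grignard reagent 13 (not isolated)
Conditions: 12, iPrMgCl·LiCl, THF, −40 °C; LaCl3·2LiCl; then 10, −78 to −40 °C; pH 7 buffer
Reagents that add atoms: none
Why: Iodine–magnesium exchange (iodide before bromide) and 1,2-addition of the aryl Grignard to the dienone carbonyl C3 (Stork–Danheiser-type addition to a vinylogous ester), which should outrun attack on the lactone; this fixes C2' on C3 without any regiochemical choice.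

Step 10
Reactants: 14 bromo carbinol lactone
Product: 16 nine-membered hydroxy ketone (ring B C1' acylated by C7; C9' freed as CH2OH; both C3 epimers), via dilithio aryllithium alkoxide 15 (not isolated)
Conditions: t-BuLi (3.2 equiv), THF (0.005 M), −100 °C; then to −40 °C; aq. NH4Cl
Reagents that add atoms: none
Why: Parham cyclisation; bromine–lithium exchange at −100 °C should outrun attack of t-BuLi on the lactone, and the aryllithium should acylate itself on the lactone carbonyl from the tether face (anti to the C8 methyl) to close the nine-membered ring.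

Step 11
Reactants: 16 nine-membered hydroxy ketone
Product: 17 nine-membered triol (C7–OH; epimers at C3 and C7)
Conditions: NaBH4, MeOH, 0 °C
Reagents that add atoms: none
Why: Borohydride reduction of the aryl ketone; the C7 configuration is irrelevant because C7 is ionised in step 12.

Step 12
Reactants: 17 nine-membered triol
Product: 19 target CNP0322364.1, via eight-membered phenol diol 18 (not isolated)
Conditions: BF3·OEt2 (3 equiv), 4 Å molecular sieves, CH2Cl2, −78 to 0 °C
Reagents that add atoms: none
Why: BF3 should abstract one methoxy group of the C4 ketal to give a methoxy-stabilised pentadienyl cation (C4/C6/C2); ring B then shifts from the carbinol carbon C3 to C2 through a phenonium-type bridge and the protonated 2,4-dienone loses H-2, so ring A aromatises, the nine-membered carbocycle contracts to the eight-membered one, the C2–C2' bond forms and C3–OH is left next to C4–OMe. The closest known reaction types are the quinol (dienone–phenol) rearrangement and the pinacol-type 1,2-aryl shift of α-hydroxy ketals. On warming, the p-methoxybenzylic C7–OH should ionise and C9'–OH capture the cation in an SN1 cycloetherification (formally 5-exo-tet) that closes the tetrahydrofuran. C7 is the only new stereocentre and is fixed by the ring system, because the two-atom oxygen bridge can span C7 and C8' only on the face that C9' occupies, and the ether closure is reversible so the cis-bridged product should accumulate. The step needs ketal ionisation to precede loss of the tertiary C3–OH and the shift to go to C2, not C4: the ketal gives the better (oxocarbenium) cation, a shift to C4 would enlarge the ring and give a dienone that cannot aromatise and so reverts, while the shift to C2 relieves ring strain and ends irreversibly in the phenol. Anhydrous conditions keep the C4 methoxy group from being lost by hydrolysis.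

**Compound list**

1 | 3-hydroxy-4,5-dimethoxybenzaldehyde | O=Cc1cc(O)c(OC)c(OC)c1 | starting material
2 | 3-(benzyloxy)-4,5-dimethoxybenzaldehyde | O=Cc1cc(OCc2ccccc2)c(OC)c(OC)c1 | intermediate
3 | dimethyl succinate | COC(=O)CCC(=O)OC | starting material
4 | (E)-4-[3-(benzyloxy)-4,5-dimethoxyphenyl]-3-(methoxycarbonyl)but-3-enoic acid | COC(=O)/C(CC(=O)O)=C/c1cc(OCc2ccccc2)c(OC)c(OC)c1 | intermediate
5 | (3R)-4-[3-(benzyloxy)-4,5-dimethoxyphenyl]-3-(methoxycarbonyl)butanoic acid | COC(=O)[C@H](Cc1cc(OCc2ccccc2)c(OC)c(OC)c1)CC(=O)O | intermediate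
6 | (3R)-4-[3-(benzyloxy)-4,5-dimethoxyphenyl]-3-(hydroxymethyl)butanoic acid (not isolated) | OC[C@H](Cc1cc(OCc2ccccc2)c(OC)c(OC)c1)CC(=O)O | intermediate
7 | (4R)-4-[3-(benzyloxy)-4,5-dimethoxybenzyl]dihydrofuran-2(3H)-one | O=C1OC[C@H](Cc2cc(OCc3ccccc3)c(OC)c(OC)c2)C1 | intermediate
8 | (3R,4R)-4-[3-(benzyloxy)-4,5-dimethoxybenzyl]-3-methyldihydrofuran-2(3H)-one (trans) | O=C1OC[C@H](Cc2cc(OCc3ccccc3)c(OC)c(OC)c2)[C@H]1C | intermediate
9 | (3R,4R)-4-(3-hydroxy-4,5-dimethoxybenzyl)-3-methyldihydrofuran-2(3H)-one | O=C1OC[C@H](Cc2cc(O)c(OC)c(OC)c2)[C@H]1C | intermediate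
10 | (3R,4R)-3-methyl-4-[(4,4,5-trimethoxy-3-oxocyclohexa-1,5-dien-1-yl)methyl]dihydrofuran-2(3H)-one (o-quinone monoketal of ring A, carbonyl at C3, ketal at C4) | O=C1OC[C@H](CC2=CC(=O)C(OC)(OC)C(OC)=C2)[C@H]1C | intermediate
11 | 5-bromo-1,2,3-trimethoxybenzene | COc1cc(Br)cc(OC)c1OC | starting material
12 | 5-bromo-4-iodo-1,2,3-trimethoxybenzene | COc1cc(Br)c(I)c(OC)c1OC | intermediate
13 | (6-bromo-2,3,4-trimethoxyphenyl)magnesium chloride, LiCl complex (not isolated) | COc1cc(Br)c([Mg]Cl)c(OC)c1OC | intermediate
14 | (3R,4R)-4-{[3-(6-bromo-2,3,4-trimethoxyphenyl)-3-hydroxy-4,4,5-trimethoxycyclohexa-1,5-dien-1-yl]methyl}-3-methyldihydrofuran-2(3H)-one, both epimers at the carbinol carbon C3 | O=C1OC[C@H](CC2=CC(O)(c3c(Br)cc(OC)c(OC)c3OC)C(OC)(OC)C(OC)=C2)[C@H]1C | intermediate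
15 | dilithio form of 14: lithium alkoxide at C3–O and aryllithium at C1' of ring B (not isolated) | O=C1OC[C@H](CC2=CC(O[Li])(c3c([Li])cc(OC)c(OC)c3OC)C(OC)(OC)C(OC)=C2)[C@H]1C | intermediate
16 | nine-membered hydroxy ketone: ring atoms C1', C7(=O), C8(R, CH3), C8'(R, CH2OH), C7', C1, C2, C3(OH), C2'; ring A still the dienol C4 dimethyl ketal; both C3 epimers | OC[C@@H]1CC2=CC(O)(c3c(OC)c(OC)c(OC)cc3C(=O)[C@@H]1C)C(OC)(OC)C(OC)=C2 | intermediate
17 | nine-membered triol: as 16 with C7 as CH–OH; epimers at C3 and C7, (8R,8'R) | OC[C@@H]1CC2=CC(O)(c3c(OC)c(OC)c(OC)cc3C(O)[C@@H]1C)C(OC)(OC)C(OC)=C2 | intermediate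
18 | eight-membered phenol diol: dibenzocyclooctadiene with C3–OH, C7–OH and C9'H2OH, (8R,8'R) (not isolated) | OC[C@@H]1Cc2cc(OC)c(OC)c(O)c2-c2c(OC)c(OC)c(OC)cc2C(O)[C@@H]1C | intermediate
19 | CNP0322364.1, (7R,8R,8'R)-7,9'-epoxy-dibenzocyclooctadiene lignan with C3–OH | COc1cc2c(c(O)c1OC)-c1c(cc(OC)c(OC)c1OC)[C@@H]1OC[C@H](C2)[C@H]1C | target

**Totals.** Total step count: 12. Longest linear sequence: 11 steps (steps 1–7 and 9–12); step 8 is a one-step branch.

**Steps most likely to fail**

1. Step 10 (nine-membered ring closure). The aryllithium may be quenched by proton transfer (lactone α-hydrogen) or may react between molecules before it reaches the lactone carbonyl, since a medium ring with an E-configured ring alkene has to form. Fallback: set out from 14 and reduce the lactone with iBu2AlH (CH2Cl2, −78 °C) to the lactol F1. After deprotonation of both hydroxyl groups and bromine–lithium exchange (t-BuLi, −100 °C, then warming), the aryllithium should add to the ring-opened aldehyde, a more electrophilic and conformationally freer acceptor. This gives the triol directly and comes back to the route at 17, without step 11.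

2. Step 9 (aryl addition to the dienone ketal). The doubly ortho-substituted Grignard reagent may add slowly, so that the labile dienone ketal dimerises or the reagent attacks the lactone or loses MgClBr to an aryne. Fallback: reverse the order of the two aryl–carbon bonds, setting out from 9. Commercial 5-iodo-1,2,3-trimethoxybenzene is brominated (N-bromosuccinimide, MeCN) to 4-bromo-5-iodo-1,2,3-trimethoxybenzene F2. Iodine–magnesium exchange gives (2-bromo-3,4,5-trimethoxyphenyl)magnesium chloride F3, which opens the lactone of 9 (excess reagent, the phenol being deprotonated first) to the keto alcohol F4. NaBH4 gives the diol F5, and PhI(OAc)2 in methanol gives the dienone ketal F6. Bromine–lithium exchange (t-BuLi, −100 °C) then closes the ring by intramolecular 1,2-addition of C2' to the C3 carbonyl, and the route is rejoined at 17.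

3. Step 12 (key step). The C7 cation may be captured by the wrong oxygen (C3–OH before the shift, the new phenol after it) or lose H-8 to a styrene and so scramble C8, and water released too early may hydrolyse the ketal cation so that the C4 methyl group is lost. Fallback: set out from 16 and run the acid-triggered aryl shift at the ketone level (BF3·OEt2, 4 Å sieves, CH2Cl2, −78 °C), where no C7 cation can form, to give the eight-membered keto phenol F7. The tetrahydrofuran is then closed by reductive cycloetherification (Et3SiH, BF3·OEt2, CH2Cl2, −78 °C), hydride reaching the hemiketal-derived oxocarbenium ion from the only open face. This comes back to the route at 19.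

**Further compounds**

F1 | step 10 | lactol of 14: (4R,5R... as in 14) 2-hydroxy-tetrahydrofuran in place of the lactone, anomer and C3 epimer mixture | OC1OC[C@H](CC2=CC(O)(c3c(Br)cc(OC)c(OC)c3OC)C(OC)(OC)C(OC)=C2)[C@H]1C
F2 | step 9 | 4-bromo-5-iodo-1,2,3-trimethoxybenzene | COc1cc(I)c(Br)c(OC)c1OC
F3 | step 9 | (2-bromo-3,4,5-trimethoxyphenyl)magnesium chloride | COc1cc([Mg]Cl)c(Br)c(OC)c1OC
F4 | step 9 | (2R,3R)-1-(2-bromo-3,4,5-trimethoxyphenyl)-4-hydroxy-3-(3-hydroxy-4,5-dimethoxybenzyl)-2-methylbutan-1-one | OC[C@H](Cc1cc(O)c(OC)c(OC)c1)[C@@H](C)C(=O)c1cc(OC)c(OC)c(OC)c1Br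
F5 | step 9 | (2R,3R)-1-(2-bromo-3,4,5-trimethoxyphenyl)-3-(3-hydroxy-4,5-dimethoxybenzyl)-2-methylbutane-1,4-diol, C1 epimers | OC[C@H](Cc1cc(O)c(OC)c(OC)c1)[C@@H](C)C(O)c1cc(OC)c(OC)c(OC)c1Br
F6 | step 9 | dienone ketal of F5: ring A as 4,4,5-trimethoxy-3-oxocyclohexa-1,5-dien-1-yl | OC[C@H](CC1=CC(=O)C(OC)(OC)C(OC)=C1)[C@@H](C)C(O)c1cc(OC)c(OC)c(OC)c1Br
F7 | step 12 | eight-membered keto phenol: dibenzocyclooctadiene with C3–OH, C7=O and C9'H2OH, (8R,8'R) | OC[C@@H]1Cc2cc(OC)c(OC)c(O)c2-c2c(OC)c(OC)c(OC)cc2C(=O)[C@@H]1C
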